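## The problem

- Compound 27 is an ester of two aldol-type polypropionate halves. The acyl chain C1–C7 has the C1 ester carbonyl, C2–CH3, C3–OH, C4–CH3, the C5 ketone and C6–CH3, and C6 is bonded to C2 of a 3,5,6-trimethyl-4H-pyran-4-one (ring P). The alcohol half is joined through carbinol C5′ of a 4′,6′-dimethylnonane-3′,7′-dione (C1′–C9′).
- The two halves meet at the most crowded point. O–C5′ lies between two branched carbons and β to two ketones, so any base that enolises C4′ or C6′ expels the carboxylate. C3–OH is β to C1 and C5 (retro-aldol, dehydration), and the 1,5-diketone can close on itself by aldol reaction.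
- Five of the six stereocentres (C2 R, C4 S, C6 S, C4′ R, C6′ R) are α to a carbonyl group. C6 lies between the C5 ketone and the vinylogous ester of ring P, is the most acidic carbon, and must be set late and without base.
- C2–C3–C4 is the anti,anti stereotriad, which aldol and crotylation routes reach only against the Felkin preference of the aldehyde. No centre of one half can control the other half across the ester, and C4 can hardly control C6 across the ketone.
- In the segment O=C1–C2H(CH3)–C3H(OH)–C4H(CH3)–C5=O, C2 and C4 are mirror images across C3. The segment is therefore a desymmetrised meso-3-hydroxy-2,4-dimethylglutaryl unit, the opened form of an all-cis substituted six-membered cyclic anhydride (oxane-2,6-dione ring).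
- C5′ bears two identical (R)-CH(CH3)C(=O)CH2CH3 arms and is chirotopic but not stereogenic. Its configuration never has to be controlled, and the alcohol has almost no bias of its own at the reacting oxygen.
- These two features make the key step possible. The alcohol half opens the meso anhydride, which forms the hindered ester, fixes C2, C3 and C4 in the absolute sense, and frees the C5 carboxyl group for the last C–C bond.

## Retrosynthesis

**27 ⇒ 26.** Only the O–Si bond at C3 is cut. C3–OH must be masked because a free β-hydroxy acid chloride cannot exist. A silyl ether comes off with buffered HF, the one reagent class that is neither basic nor oxidising. Removal must be mild enough to leave C6, the β-acyloxy ketones and the β-hydroxy ketone untouched.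

**26 ⇒ 25 + 21 (C5–C6).**
- The neighbouring cut C6–C2 of ring P would need a metallated pyranone and an α-halo ketone, and the cut C4–C5 has no polar logic.
- Cutting C5–C6 uses the very carboxyl group that the anhydride opening sets free, and it makes the most labile centre the last one set.
- Chloride 21 is racemic and carries no other stereocentre. Acid chloride 25 holds everything else.
- The forward reaction must join an α-branched acyl group to a secondary radical-type carbon, choose the face at C6 by catalyst control, and run without base.

**25 ⇒ 24 ⇒ 22.** No skeletal bond is cut.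
- The C7′ ketone is carried as a silylated carbinol, because an aldehyde with a β-ketone (needed to build C5′) would racemise.
- Oxidation after the acylation erases C7′ and the stereogenicity of C5′.
- The transient C7′ alcohol 23 must not take over the acyl group.

**22 ⇒ 9 + 16 (C1–O5′, key step).**
- The same bond is cut as in an ordinary esterification, but before the acyl chain is finished, and the partner is the achiral meso anhydride 9 instead of a chiral acid.
- Anhydride 9 has no chirality, needs no coupling reagent, reacts only once and delivers the C5 acid. Hemiester 22 has seven stereocentres.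
- The anti,anti triad can thus be made in the achiral series by two-directional substrate control.
- The forward reaction must make the oxygen of 16 attack the carbonyl next to the (R)-configured α-carbon, under conditions too mild for E1cB or retro-aldol cleavage.

**9 ⇒ 8 ⇒ 7 ⇒ 6 ⇒ 4 ⇒ 3 ⇒ 1 + 2.**
- The ring C–O bond of 9 and the oxidation levels at C1 and C5 go back to meso diol 6.
- The two C–H and two C–O bonds made at C2/C1 and C4/C5 are cut at once, which leads to the bis-isopropenyl carbinol ether 4.
- One hydroboration sets C2 and C4 relative to C3.
- Dienol 3 comes from two three- and four-carbon commodity reagents.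

**16 ⇒ 12 + 13 (C4′–C5′), 12 ⇒ 11 ⇒ 10.**
- The aldol cut gives pentan-3-one 13 and aldehyde 12, itself the protected dimer of propanal 10.
- Only the 1,3-anti relation of the two methyl groups matters. The anti/Felkin and the syn/anti-Felkin adduct converge on the same 24.
- One centre (C6′) is set by catalysis, and C4′ is relayed from it.

**21 ⇒ 20 ⇒ 19 ⇒ 18 ⇒ 13.** The C–Cl bond, the C–CH3 bond and the C=O of the side chain are taken back to the symmetric tetramethylpyranone 18. This is a one-flask condensate of 13 with acetic acid. Its symmetry removes every regiochemical question in the oxidation of one methyl group.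

## Roads not taken

**Alternative 1: C1–O5′ cut between the finished acid A1 and the hydroxy diketone A2 (the obvious route).**
- Forward key step: Yamaguchi esterification to 26.
- A1 must be made as a single enantiomer with the anti,anti triad, which requires a mismatched aldol or crotylation sequence.
- Its labile C6 centre then has to survive triethylamine and 4-(dimethylamino)pyridine together with a very hindered alcohol.
- The ester-forming step sets no stereocentre. In the chosen plan the same bond formation does the stereochemical work for three centres, and C6 does not yet exist when the ester is made.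

**Alternative 2: cut of the ester by a retro-Claisen relation.**
- Target 27 would arise from the linear δ-hydroxy-β-diketone A3 by attack of O5′ on C1 (six-membered hemiketal) and cleavage of the C1–CH(CH3) bond.
- The idea is attractive because no esterification is needed.
- A3 is an isomer of 27 and no simpler. It has more stereocentres, one of them in a β-diketone, and it equilibrates with hemiketals.
- C3–OH flanks the same β-diketone from the other side and can trigger the opposite cleavage.
- The run-up to A3 costs more than the key step saves.

**Alternative 3: C3–C4 cut, an anti aldol union of ketone A4 (after E-selective enolisation) with aldehyde A5.**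
- It would form a C–C bond and two centres at once and relay them from C6.
- The required 2,3-anti relation is the anti-Felkin one, which E-enolates disfavour.
- A5 is an α-formyl ester and racemises through its enol.
- A4 offers its more acidic C6–H to the enolising reagent.
- The chosen plan takes the triad from a meso ring, where the Felkin question does not arise.

Key step: step 14

Assumption: the antipode written for the isothiourea (step 14) follows the model given there; both antipodes are commercial, so the sense can be corrected without change of the route. Both antipodes of the bis(oxazoline) (step 17) are commercial too, and whichever gives 6S is meant.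

## Steps

Step 1
Reactants: 1 methacrolein; 2 isopropenylmagnesium bromide
Product: 3 2,4-dimethylpenta-1,4-dien-3-ol
Conditions: THF, −78 °C to 0 °C; aq NH4Cl
Reagents that add atoms: none
Why: Grignard 1,2-addition to an enal; 3 is achiral with two identical isopropenyl arms, and this symmetry is kept until step 14.

Step 2
Reactants: 3 2,4-dimethylpenta-1,4-dien-3-ol
Product: 4 tert-butyl[(2,4-dimethylpenta-1,4-dien-3-yl)oxy]dimethylsilane
Conditions: TBSCl, imidazole, DMF, rt
Reagents that add atoms: tert-butyldimethylsilyl chloride, CC(C)(C)[Si](C)(C)Cl
Why: Standard silylation; the bulky ether raises the facial bias of step 3 and masks the future C3–OH until the last step.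

Step 3
Reactants: 4 tert-butyl[(2,4-dimethylpenta-1,4-dien-3-yl)oxy]dimethylsilane
Product: 6 (2R,3s,4S)-3-[(tert-butyldimethylsilyl)oxy]-2,4-dimethylpentane-1,5-diol (meso, anti,anti), via bis(9-BBN) adduct 5 (not isolated)
Conditions: 9-BBN (2.6 equiv), THF, 0 °C to rt; then NaOH, H2O2, 0 °C
Reagents that add atoms: hydrogen peroxide, OO; 9-borabicyclo[3.3.1]nonane, B1C2CCCC1CCC2 (atoms kept only in 5)
Why: Two-directional hydroboration–oxidation of a 1,1-disubstituted allylic silyl ether; the bulky borane attacks each alkene in the conformer of least allylic strain (carbinol C–H near the C=C plane) and anti to the other branch, the known 2,3-anti preference of 9-BBN. The same bias acts at both ends, so C2 and C4 are set together relative to C3; the unsymmetrical syn,anti isomer is a diastereomer and is removed by chromatography.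

Step 4
Reactants: 6 meso anti,anti diol
Product: 7 (2R,3r,4S)-3-[(tert-butyldimethylsilyl)oxy]-2,4-dimethylpentanedial (meso)
Conditions: (COCl)2, DMSO, CH2Cl2, −78 °C; Et3N, −78 °C to −20 °C
Reagents that add atoms: none
Why: Swern oxidation; both hydroxyl groups are activated before the base is added, which avoids the lactol and lactone that stepwise oxidants give with 1,5-diols, and the low temperature keeps the α-centres.

Step 5
Reactants: 7 meso dialdehyde
Product: 8 (2R,3r,4S)-3-[(tert-butyldimethylsilyl)oxy]-2,4-dimethylpentanedioic acid (meso)
Conditions: NaClO2, NaH2PO4, 2-methylbut-2-ene, t-BuOH/H2O, 0 °C to rt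
Reagents that add atoms: sodium chlorite, [Na+].[O-]Cl=O
Why: Pinnick oxidation; the weakly acidic buffer does not epimerise α-branched aldehydes and leaves the silyl ether.

Step 6
Reactants: 8 meso diacid
Product: 9 (3R,4r,5S)-4-[(tert-butyldimethylsilyl)oxy]-3,5-dimethyloxane-2,6-dione (meso anhydride, all three substituents cis)
Conditions: DCC, CH2Cl2, 0 °C to rt; filtration
Reagents that add atoms: none
Why: Carbodiimide dehydration of a glutaric acid to the six-membered anhydride under neutral conditions; the chain anti,anti relation corresponds to the all-cis ring with both methyl groups equatorial, so there is no drive to epimerise.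

Step 7
Reactants: 10 propanal (two molecules)
Product: 11 (2S,3S)-3-hydroxy-2-methylpentanal
Conditions: L-proline (10 mol %), DMF, 4 °C, slow addition of 10
Reagents that add atoms: none
Why: Proline-catalysed enamine aldol dimerisation of propanal; L-proline gives the anti (2S,3S) adduct through the hydrogen-bonded enamine transition state. Only C2 (the future C6′) is kept to the end; C3 (the future C7′) is oxidised in step 15.

Step 8
Reactants: 11 (2S,3S)-3-hydroxy-2-methylpentanal
Product: 12 (2S,3S)-2-methyl-3-[(triethylsilyl)oxy]pentanal
Conditions: TESOTf, 2,6-lutidine, CH2Cl2, −78 °C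
Reagents that add atoms: triethylsilyl trifluoromethanesulfonate, CC[Si](CC)(CC)OS(=O)(=O)C(F)(F)F
Why: Low-temperature silylation with a hindered weak base does not epimerise the α-centre and stops oligomerisation of the aldol; the minor syn isomer is removed here by chromatography.

Step 9
Reactants: 13 pentan-3-one; 12 (2S,3S)-2-methyl-3-[(triethylsilyl)oxy]pentanal
Product: 16 (4R,5R,6R,7S)-5-hydroxy-4,6-dimethyl-7-[(triethylsilyl)oxy]nonan-3-one, via E-enolborinate 14 (not isolated), via boron aldolate 15 (not isolated)
Conditions: Cy2BCl, Et3N, Et2O, 0 °C; 12, −78 °C to −20 °C; H2O2, MeOH, pH 7 buffer, 0 °C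
Reagents that add atoms: dicyclohexylboron chloride, ClB(C1CCCCC1)C1CCCCC1 (atoms kept only in 14 and 15)
Why: Boron aldol reaction; Cy2BCl/Et3N gives the E-enolborinate, the Zimmerman–Traxler chair gives 4′,5′-anti, and Felkin attack on the α-methyl aldehyde, which E-enolates favour, gives 5′,6′-syn, so C4′ is relayed from C6′. Only the 1,3-anti relation of the two methyl groups counts, because the syn/anti-Felkin adduct converges on the same 24 once C5′ loses its stereogenicity in step 15.

Step 10
Reactants: 13 pentan-3-one
Product: 18 2,3,5,6-tetramethyl-4H-pyran-4-one, via triketone 17 (not isolated)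
Conditions: AcOH, polyphosphoric acid, 100 °C
Reagents that add atoms: acetic acid, CC(=O)O
Why: Classical one-flask pyranone synthesis: acid-mediated C-acetylation of the ketone at both α-carbons gives 3,5-dimethylheptane-2,4,6-trione, which cyclodehydrates in the same medium.

Step 11
Reactants: 18 2,3,5,6-tetramethyl-4H-pyran-4-one
Product: 19 3,5,6-trimethyl-4-oxo-4H-pyran-2-carbaldehyde
Conditions: SeO2 (1 equiv), 1,4-dioxane, reflux
Reagents that add atoms: selenium dioxide, O=[Se]=O
Why: Riley oxidation; only the methyl groups at C2 and C6 can enolise vinylogously, and the symmetry of 18 makes them equivalent, so one equivalent of oxidant gives one aldehyde.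

Step 12
Reactants: 19 3,5,6-trimethyl-4-oxo-4H-pyran-2-carbaldehyde
Product: 20 2-(1-hydroxyethyl)-3,5,6-trimethyl-4H-pyran-4-one (racemic)
Conditions: MeMgBr, THF, −78 °C; aq NH4Cl
Reagents that add atoms: methylmagnesium bromide, C[Mg]Br
Why: Grignard addition to the aldehyde, which at −78 °C is far more electrophilic than the cross-conjugated ring carbonyl; the racemate suffices because step 17 is stereoconvergent.

Step 13
Reactants: 20 2-(1-hydroxyethyl)-3,5,6-trimethyl-4H-pyran-4-one
Product: 21 2-(1-chloroethyl)-3,5,6-trimethyl-4H-pyran-4-one (racemic)
Conditions: SOCl2, CH2Cl2, 0 °C to rt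
Reagents that add atoms: thionyl chloride, O=S(Cl)Cl
Why: Chlorodehydroxylation of an activated, benzylic-type alcohol; no base is present, so elimination to the vinylpyranone is avoided.

Step 14
Reactants: 9 meso anhydride; 16 (4R,5R,6R,7S)-5-hydroxy-4,6-dimethyl-7-[(triethylsilyl)oxy]nonan-3-one
Product: 22 hemiester: O5′ of 16 acylated by C1 of (2R,3R,4S)-3-[(tert-butyldimethylsilyl)oxy]-2,4-dimethylpentanedioic acid, C5 carboxyl free
Conditions: 9 (1.3 equiv), (2S,3R)-3-isopropyl-2-phenyl-3,4-dihydro-2H-benzo[4,5]thiazolo[3,2-a]pyrimidine (HyperBTM, 20 mol %), iPr2NEt (1.0 equiv), CH2Cl2, −40 °C to −10 °C; aq citric acid; chromatography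
Reagents that add atoms: none
Why: Proposed new method: the isothiourea adds reversibly to either carbonyl of 9 and gives two diastereomeric acyl isothiouronium carboxylates that interconvert through 9 (Curtin–Hammett situation), and the internal carboxylate takes the proton of 16 while its oxygen attacks the acyl carbon in the rate- and selectivity-determining step. The closest known reaction types are the opening of 3-silyloxyglutaric anhydrides by chiral secondary alcohols under 4-(dimethylamino)pyridine catalysis and the isothiourea-catalysed kinetic resolution of α-branched acids, as mixed anhydrides, with hindered secondary alcohols; new is their union on a meso 2,4-dimethylglutaric anhydride with a fragment alcohol. No ring is closed; the oxane-2,6-dione ring of 9 is opened at its C1–O bond. No stereocentre is made by bond formation: C2, C3 and C4 stand in 9 in the right relative sense, and the choice of the carbonyl next to the (R)-configured α-carbon fixes them as 2R,3R,4S. The control element is the catalyst: the 1,5 S···O contact holds the acyl group coplanar with the cation, the phenyl group shields one face, the alcohol comes from the other face anti to the C3 branch (Felkin-type), and only the (R)-configured α-carbon then turns H instead of CH3 towards the catalyst. The step needs group selectivity (C1 against C5), a single acylation and freedom from E1cB loss of the new carboxylate. The substrates secure the first by carrying the two oppositely configured methyl-bearing carbons directly next to the competing carbonyls and by the near-identity of the two branches at C5′ of 16, which leaves little bias against the catalyst; the second because the product is a carboxylate; the third because nothing more basic than iPr2NEt is present below 0 °C. The two possible products are diastereomers, so residual wrong-sense opening is removed by chromatography.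

Step 15
Reactants: 22 hemiester
Product: 24 diketo hemiester: (4R,6R)-4,6-dimethyl-3,7-dioxononan-5-yl ester at C1 of (2R,3R,4S)-3-[(tert-butyldimethylsilyl)oxy]-2,4-dimethylpentanedioic acid, C5 carboxyl free, via C7′ alcohol 23 (not isolated)
Conditions: IBX (3 equiv), DMSO, rt
Reagents that add atoms: none
Why: IBX in DMSO cleaves triethylsilyl ethers in the presence of tert-butyldimethylsilyl ethers and oxidises the freed alcohol in the same flask, so 23 has little time for 1,3-acyl migration. The oxidation removes C7′ and makes the two arms identical, so C5′ ceases to be a stereocentre.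

Step 16
Reactants: 24 diketo hemiester
Product: 25 acid chloride of 24 (C5 = COCl, all stereocentres unchanged)
Conditions: 1-chloro-N,N,2-trimethylprop-1-en-1-amine, CH2Cl2, 0 °C; evaporation, used at once
Reagents that add atoms: 1-chloro-N,N,2-trimethylprop-1-en-1-amine, CC(C)=C(Cl)N(C)C
Why: Neutral acid chloride formation with an α-chloroenamine releases neither HCl nor base, so the silyl ether, the β-acyloxy ketones and C4 survive.

Step 17
Reactants: 25 acid chloride; 21 2-(1-chloroethyl)-3,5,6-trimethyl-4H-pyran-4-one (racemic, 1.5 equiv)
Product: 26 (4R,6R)-4,6-dimethyl-3,7-dioxononan-5-yl (2R,3R,4S,6S)-3-[(tert-butyldimethylsilyl)oxy]-2,4-dimethyl-5-oxo-6-(3,5,6-trimethyl-4-oxo-4H-pyran-2-yl)heptanoate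
Conditions: NiCl2(dme) (10 mol %), C2-symmetric 2,2′-(propane-2,2-diyl)bis(4-phenyl-4,5-dihydro-1,3-oxazole) (22 mol %; the antipode that gives 6S), manganese powder (3 equiv), 2,6-dimethylbenzoic acid (0.75 equiv), 3 Å molecular sieves, DMA/THF 3:7, 20 °C
Reagents that add atoms: none
Why: Nickel-catalysed asymmetric reductive acyl cross-coupling of an acid chloride with a racemic secondary benzylic-type chloride: zerovalent nickel inserts into the C–Cl bond of 25, 21 is reduced to the planar C6 radical (both enantiomers converge), and radical capture and reductive elimination within the chiral bis(oxazoline) complex set C6 as S under catalyst control. The medium is weakly acidic and free of base, so the β-acyloxy ketones, C4 and the new C6 are not enolised, and allylic strain with the C3 methyl group of ring P holds C6–H in the ring plane and lowers its kinetic acidity.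

Step 18
Reactants: 26 silyl ether
Product: 27 (4R,6R)-4,6-dimethyl-3,7-dioxononan-5-yl (2R,3R,4S,6S)-3-hydroxy-2,4-dimethyl-5-oxo-6-(3,5,6-trimethyl-4-oxo-4H-pyran-2-yl)heptanoate (target)
Conditions: HF·pyridine, pyridine, THF, 0 °C to rt
Reagents that add atoms: none
Why: Fluoride-driven desilylation in a buffered, non-basic medium; no condition for E1cB, retro-aldol or enolisation at C6 is created, and no stereocentre is touched.

## Compound list

1 | methacrolein (2-methylprop-2-enal) | C=C(C)C=O | starting material
2 | isopropenylmagnesium bromide | C=C(C)[Mg]Br | starting material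
3 | 2,4-dimethylpenta-1,4-dien-3-ol | C=C(C)C(O)C(C)=C | intermediate
4 | tert-butyl[(2,4-dimethylpenta-1,4-dien-3-yl)oxy]dimethylsilane | C=C(C)C(O[Si](C)(C)C(C)(C)C)C(C)=C | intermediate
5 | 1,5-bis(9-borabicyclo[3.3.1]nonan-9-yl) adduct of 4 (anti,anti, meso) | B1(C[C@H](C)[C@H](O[Si](C)(C)C(C)(C)C)[C@H](C)CB2C3CCCC2CCC3)C2CCCC1CCC2 | intermediate
6 | (2R,3s,4S)-3-[(tert-butyldimethylsilyl)oxy]-2,4-dimethylpentane-1,5-diol | OC[C@H](C)[C@H](O[Si](C)(C)C(C)(C)C)[C@H](C)CO | intermediate
7 | (2R,3r,4S)-3-[(tert-butyldimethylsilyl)oxy]-2,4-dimethylpentanedial | O=C[C@H](C)[C@H](O[Si](C)(C)C(C)(C)C)[C@H](C)C=O | intermediate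
8 | (2R,3r,4S)-3-[(tert-butyldimethylsilyl)oxy]-2,4-dimethylpentanedioic acid | OC(=O)[C@H](C)[C@H](O[Si](C)(C)C(C)(C)C)[C@H](C)C(O)=O | intermediate
9 | (3R,4r,5S)-4-[(tert-butyldimethylsilyl)oxy]-3,5-dimethyloxane-2,6-dione | O=C1[C@H](C)[C@H](O[Si](C)(C)C(C)(C)C)[C@H](C)C(=O)O1 | intermediate
10 | propanal | CCC=O | starting material
11 | (2S,3S)-3-hydroxy-2-methylpentanal | O=C[C@@H](C)[C@@H](O)CC | intermediate
12 | (2S,3S)-2-methyl-3-[(triethylsilyl)oxy]pentanal | O=C[C@@H](C)[C@@H](O[Si](CC)(CC)CC)CC | intermediate
13 | pentan-3-one | CCC(=O)CC | starting material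
14 | (E)-dicyclohexyl(pent-2-en-3-yloxy)borane | C/C=C(/OB(C1CCCCC1)C1CCCCC1)CC | intermediate
15 | O5′-dicyclohexylboryl aldolate of 16 | CCC(=O)[C@H](C)[C@H](OB(C1CCCCC1)C1CCCCC1)[C@@H](C)[C@@H](O[Si](CC)(CC)CC)CC | intermediate
16 | (4R,5R,6R,7S)-5-hydroxy-4,6-dimethyl-7-[(triethylsilyl)oxy]nonan-3-one | CCC(=O)[C@H](C)[C@H](O)[C@@H](C)[C@@H](O[Si](CC)(CC)CC)CC | intermediate
17 | 3,5-dimethylheptane-2,4,6-trione | CC(=O)C(C)C(=O)C(C)C(C)=O | intermediate
18 | 2,3,5,6-tetramethyl-4H-pyran-4-one | Cc1oc(C)c(C)c(=O)c1C | intermediate
19 | 3,5,6-trimethyl-4-oxo-4H-pyran-2-carbaldehyde | O=Cc1oc(C)c(C)c(=O)c1C | intermediate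
20 | 2-(1-hydroxyethyl)-3,5,6-trimethyl-4H-pyran-4-one (racemic) | CC(O)c1oc(C)c(C)c(=O)c1C | intermediate
21 | 2-(1-chloroethyl)-3,5,6-trimethyl-4H-pyran-4-one (racemic) | CC(Cl)c1oc(C)c(C)c(=O)c1C | intermediate
22 | hemiester of 16 (O5′) with C1 of the (2R,3R,4S)-silyloxy diacid, C5 acid free | CCC(=O)[C@H](C)[C@H](OC(=O)[C@H](C)[C@H](O[Si](C)(C)C(C)(C)C)[C@H](C)C(O)=O)[C@@H](C)[C@@H](O[Si](CC)(CC)CC)CC | intermediate
23 | C7′ alcohol from 22 (triethylsilyl group lost) | CCC(=O)[C@H](C)[C@H](OC(=O)[C@H](C)[C@H](O[Si](C)(C)C(C)(C)C)[C@H](C)C(O)=O)[C@@H](C)[C@@H](O)CC | intermediate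
24 | diketo hemiester, (4R,6R)-4,6-dimethyl-3,7-dioxononan-5-yl at C1, C5 acid free | CCC(=O)[C@H](C)C(OC(=O)[C@H](C)[C@H](O[Si](C)(C)C(C)(C)C)[C@H](C)C(O)=O)[C@@H](C)C(=O)CC | intermediate
25 | acid chloride of 24 | CCC(=O)[C@H](C)C(OC(=O)[C@H](C)[C@H](O[Si](C)(C)C(C)(C)C)[C@H](C)C(Cl)=O)[C@@H](C)C(=O)CC | intermediate
26 | 3-O-tert-butyldimethylsilyl ether of 27 | CCC(=O)[C@H](C)C(OC(=O)[C@H](C)[C@H](O[Si](C)(C)C(C)(C)C)[C@H](C)C(=O)[C@@H](C)c1oc(C)c(C)c(=O)c1C)[C@@H](C)C(=O)CC | intermediate
27 | (4R,6R)-4,6-dimethyl-3,7-dioxononan-5-yl (2R,3R,4S,6S)-3-hydroxy-2,4-dimethyl-5-oxo-6-(3,5,6-trimethyl-4-oxo-4H-pyran-2-yl)heptanoate | CCC(=O)[C@H](C)C(OC(=O)[C@H](C)[C@H](O)[C@H](C)C(=O)[C@@H](C)c1oc(C)c(C)c(=O)c1C)[C@@H](C)C(=O)CC | target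

## Step count and least certain steps

Total: 18 steps. Longest linear sequence: 11 steps (steps 1–6 and 14–18). The side branches take 3 steps (7–9) and 4 steps (10–13).

**Step 14 (key step, proposed new method).**
- Most likely failures: slow acyl transfer between two hindered partners, and too small a rate difference between the two enantiotopic carbonyls. The recognition of an α-methyl against an α-hydrogen by the catalyst is untested for purely aliphatic acyl groups. A slow catalysed path also leaves room for unselective background opening.
- Fallback with known chemistry, setting out from 9: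
  - Cinchona-alkaloid-catalysed alcoholysis with benzyl alcohol (hydroquinidine anthraquinone-1,4-diyl diether or its hydroquinine counterpart, Et2O, low temperature). The alkaloid series is chosen so that the benzyl group goes to C5. This gives the monobenzyl ester F1, with C1 as the free acid.
  - Yamaguchi esterification of F1 with 16 gives the mixed diester F2.
  - Hydrogenolysis (H2, palladium on carbon, EtOAc) comes back to the route at 22.

**Step 17.**
- Most likely failures: sluggish coupling because of the α-branch of the acyl group and the methyl group next to the reacting carbon of ring P. This would bring homocoupling of the C6 radical, direct reduction of the chloride by manganese followed by uncatalysed acylation, poor facial selectivity at C6, and ester/acid chloride interchange through a cyclic acyloxonium ion while 25 waits.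
- Fallback, setting out from 24:
  - EtSH, DCC and catalytic 4-(dimethylamino)pyridine give the S-ethyl thioester F3.
  - Zinc dust and LiCl in THF convert 21 into the organozinc chloride F4.
  - Fukuyama coupling of the two (PdCl2(PPh3)2, toluene/THF, rt) gives 26 together with its C6 epimer F5.
  - The epimers are separated by chromatography. F5 is re-equilibrated at its single strongly acidic carbon by brief contact with a weak base and separated again.
  - The route is rejoined at 26.

**Step 15.**
- Most likely failures: 1,3-migration of the acyl group from the crowded O5′ to the freed, less hindered O7′ before oxidation, or slow cleavage of the secondary triethylsilyl ether.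
- Fallback, setting out from 16, so that no free hydroxyl group ever stands next to the ester:
  - AcOH/THF/H2O gives the diol F6.
  - A sterically discriminating oxidation of the less hindered C7′ carbinol (TEMPO, PhI(OAc)2, CH2Cl2) gives the C2-symmetric hydroxy diketone F7.
  - F7 opens 9 under the conditions of step 14, and the route is rejoined at 24.

**Step 9.**
- Most likely failure: erosion of Felkin selectivity by the β-silyloxy group. This would place the two methyl groups 1,3-syn and lead to the meso-type diketone series.
- Fallback with reagent control, setting out from 12: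
  - (S)-2-(benzoyloxy)pentan-3-one F8 is made in three known steps from ethyl (S)-lactate. It is enolised with Cy2BCl and Me2NEt and added to 12.
  - Its stereocentre directs the anti aldol to the 4′R configuration, matched with Felkin attack, and gives the adduct F9.
  - Samarium diiodide (SmI2, THF/MeOH) removes the benzoyloxy group and comes back to the route at 16.

## Further compounds

F1 | step 14 | monobenzyl ester of 8 (benzyl at C5, free acid at C1; C2, C3, C4 placed as in 22) | OC(=O)[C@H](C)[C@H](O[Si](C)(C)C(C)(C)C)[C@H](C)C(=O)OCc1ccccc1
F2 | step 14 | mixed diester: benzyl ester of 22 at C5 | CCC(=O)[C@H](C)[C@H](OC(=O)[C@H](C)[C@H](O[Si](C)(C)C(C)(C)C)[C@H](C)C(=O)OCc1ccccc1)[C@@H](C)[C@@H](O[Si](CC)(CC)CC)CC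
F3 | step 17 | S-ethyl thioester of 24 at C5 | CCC(=O)[C@H](C)C(OC(=O)[C@H](C)[C@H](O[Si](C)(C)C(C)(C)C)[C@H](C)C(=O)SCC)[C@@H](C)C(=O)CC
F4 | step 17 | [1-(3,5,6-trimethyl-4-oxo-4H-pyran-2-yl)ethyl]zinc chloride (racemic) | CC([Zn]Cl)c1oc(C)c(C)c(=O)c1C
F5 | step 17 | (6R) epimer of 26 | CCC(=O)[C@H](C)C(OC(=O)[C@H](C)[C@H](O[Si](C)(C)C(C)(C)C)[C@H](C)C(=O)[C@H](C)c1oc(C)c(C)c(=O)c1C)[C@@H](C)C(=O)CC
F6 | step 15 | 5,7-dihydroxy-4,6-dimethylnonan-3-one (stereocentres placed as in 16) | CCC(=O)[C@H](C)[C@H](O)[C@@H](C)[C@@H](O)CC
F7 | step 15 | (4R,6R)-5-hydroxy-4,6-dimethylnonane-3,7-dione | CCC(=O)[C@H](C)C(O)[C@@H](C)C(=O)CC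
F8 | step 9 | (S)-2-(benzoyloxy)pentan-3-one | CCC(=O)[C@H](C)OC(=O)c1ccccc1
F9 | step 9 | (2S)-2-benzoyloxy derivative of 16 (anti aldol adduct, other centres as in 16) | C[C@H](OC(=O)c1ccccc1)C(=O)[C@H](C)[C@H](O)[C@@H](C)[C@@H](O[Si](CC)(CC)CC)CC
A1 | alternative 1 | (2R,3R,4S,6S)-3-[(tert-butyldimethylsilyl)oxy]-2,4-dimethyl-5-oxo-6-(3,5,6-trimethyl-4-oxo-4H-pyran-2-yl)heptanoic acid | OC(=O)[C@H](C)[C@H](O[Si](C)(C)C(C)(C)C)[C@H](C)C(=O)[C@@H](C)c1oc(C)c(C)c(=O)c1C
A2 | alternative 1 | (4R,6R)-5-hydroxy-4,6-dimethylnonane-3,7-dione | CCC(=O)[C@H](C)C(O)[C@@H](C)C(=O)CC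
A3 | alternative 2 | linear δ-hydroxy-β-diketone isomer of 27 (β-diketone methine labile, not assigned) | CCC(=O)[C@H](C)[C@H](O)[C@@H](C)C(=O)C(C)C(=O)[C@H](C)[C@H](O)[C@H](C)C(=O)[C@@H](C)c1oc(C)c(C)c(=O)c1C
A4 | alternative 3 | (S)-2-(3-oxopentan-2-yl)-3,5,6-trimethyl-4H-pyran-4-one | CCC(=O)[C@@H](C)c1oc(C)c(C)c(=O)c1C
A5 | alternative 3 | (4R,6R)-4,6-dimethyl-3,7-dioxononan-5-yl (R)-2-methyl-3-oxopropanoate | CCC(=O)[C@H](C)C(OC(=O)[C@H](C)C=O)[C@@H](C)C(=O)CC
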